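The cyclohexane ring (C1 quaternary methyl/vinyl carbon, C2 methylene, C3 acyloxy, C4 acrylic acid, C5 hydroxyl, C6 hydroxyisopropenyl) is cut at C6–C1 and C2–C3. The feature exploited is that the C3 oxygen and the side-chain carbon on C6 lie 1,4 across this ring, as O1 and C2 of a 2-pyrone span its C6 and C3. An enantioselective Diels–Alder reaction of planar 5-bromo-2-pyrone with methacrolein thus closes the carbocycle in one operation, sets C1, C3 and C6, keeps the lactone as a temporary bridge and leaves bromine marking C4. The C3 oxygen, born on the wrong face, is inverted when the (S)-acid is attached.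

Key step: step 2

Remark: ring locants C1–C6 are those of the first paragraph, β is the face of the C1 methyl group and α the opposite face; the sense of induction in step 2 is assumed to follow the formyl C–H···O binding model of oxazaborolidinium catalysts with α-substituted acroleins, and the antipodal catalyst would be taken if the observed sense were opposite.

Step 1
Reactants: 1 coumalic acid (2-oxo-2H-pyran-5-carboxylic acid)
Product: 2 5-bromo-2H-pyran-2-one
Conditions: NBS (1.1 equiv), LiOAc (0.2 equiv), MeCN–H2O 9:1, rt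
Reagents that add atoms: N-bromosuccinimide, O=C1CCC(=O)N1Br
Why: Hunsdiecker-type ipso-bromodecarboxylation, in which C5 of 1 is the nucleophilic β-carbon of the ring enol ether and carries the carboxylate, so electrophilic bromine adds there and loss of CO2 restores the pyrone with bromine at C5.

Step 2
Reactants: 2 5-bromo-2H-pyran-2-one; 3 methacrolein
Product: 4 (1R,4R,5R)-7-bromo-5-methyl-3-oxo-2-oxabicyclo[2.2.2]oct-7-ene-5-carbaldehyde
Conditions: 3 (5 equiv), (R)-B-(o-tolyl) diphenylprolinol oxazaborolidine protonated with HN(SO2CF3)2, [C24H25BNO][N(SO2CF3)2] (20 mol %), CH2Cl2, −40 → −20 °C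
Reagents that add atoms: none
Why: Proposed new method: the boron cation binds the formyl oxygen of 3 (anchored by the formyl C–H···O contact), lowers the enal LUMO and lets the weakly nucleophilic diene of 2 add in a concerted, asynchronous [4+2] step in which the enal CH2 bonds to pyrone C6 (ring C3) and the formyl-bearing carbon to pyrone C3 (ring C6), the pyrone giving up its aromatic stabilisation. The closest known reactions are the thermal endo-selective cycloadditions of 3- and 5-bromo-2-pyrones with acrylic and α-substituted acrylic dienophiles, which give isolable bridged lactones, and oxazaborolidinium-catalysed cycloadditions of 3 with cyclic dienes. The one new ring, the carbocycle C1–C6, is closed by intermolecular [4+2] cycloaddition, suprafacial on both partners, while the O–C(=O) unit stays as a two-atom bridge between C3 and C6. C3 and C6 are bridgeheads tied cis by that bridge; C1 is fixed relative to them by the endo placement of the catalyst-bound formyl group beneath C4=C5 (methyl toward the lactone), and in the absolute sense by the (R)-catalyst, whose phenyl group should cover the Re face of the α-carbon of 3 so that the diene adds to the Si face. The step needs regio-, endo- and enantioface selectivity: the first two rest on the innate orientation of bromopyrones (unsubstituted dienophile carbon to pyrone C6, carbonyl group under the diene), the last on the catalyst alone.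

Step 3
Reactants: 4 (1R,4R,5R)-7-bromo-5-methyl-3-oxo-2-oxabicyclo[2.2.2]oct-7-ene-5-carbaldehyde
Product: 5 (1R,4R,5S)-7-bromo-5-ethenyl-5-methyl-2-oxabicyclo[2.2.2]oct-7-en-3-one
Conditions: Ph3PCH3Br (1.2 equiv), KN(SiMe3)2 (1.1 equiv), THF, 0 °C; then 4, −78 → 0 °C
Reagents that add atoms: methyltriphenylphosphonium bromide, C[P+](c1ccccc1)(c1ccccc1)c1ccccc1.[Br-]
Why: Wittig methylenation should be clean because the formyl group sits on a quaternary carbon (no enolisation), is far more electrophilic than the bridged lactone toward the ylide, and the bridgehead C6–H cannot be deprotonated, so no stereocentre is touched.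

Step 4
Reactants: 5 (1R,4R,5S)-7-bromo-5-ethenyl-5-methyl-2-oxabicyclo[2.2.2]oct-7-en-3-one
Product: 7 (1R,4R,5S)-2-bromo-5-ethenyl-5-methyl-4-[3-(trimethylsilyl)prop-1-en-2-yl]cyclohex-2-en-1-ol, via bis(silylmethyl) carbinol 6 (not isolated)
Conditions: Me3SiCH2MgCl (5 equiv), CeCl3 (5 equiv), THF, −78 °C → rt; aq NH4Cl; then silica gel, CH2Cl2, rt
Reagents that add atoms: (trimethylsilyl)methylmagnesium chloride, C[Si](C)(C)C[Mg]Cl
Why: Cerium-mediated double addition of the weakly basic silylmethyl nucleophile to the lactone carbonyl (which opens the bridge and frees the C3 hydroxyl with its C–O bond intact) followed by Peterson elimination of the tertiary β-hydroxysilane on silica should give the allylsilane without deprotonating the allylic C6–H, so C1, C3 and C6 are retained.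

Step 5
Reactants: 7 (1R,4R,5S)-2-bromo-5-ethenyl-5-methyl-4-[3-(trimethylsilyl)prop-1-en-2-yl]cyclohex-2-en-1-ol
Product: 9 (1R,4R,5S)-2-bromo-5-ethenyl-4-(3-hydroxyprop-1-en-2-yl)-5-methylcyclohex-2-en-1-ol, via epoxysilane 8 (not isolated)
Conditions: mCPBA (1.05 equiv), NaHCO3, CH2Cl2, 0 °C; then n-Bu4NF, THF, 0 °C → rt
Reagents that add atoms: meta-chloroperoxybenzoic acid, O=C(OO)c1cccc(Cl)c1
Why: Chemoselective Prilezhaev epoxidation of the electron-rich 1,1-disubstituted allylsilane alkene (the vinyl group and the bromoalkene react far more slowly) and fluoride-triggered desilylative opening of the β-silyl oxirane (a Peterson-type 1,2-elimination) transpose the allyl unit into the 2-substituted allyl alcohol, the transient oxirane stereocentre disappearing.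

Step 6
Reactants: 9 (1R,4R,5S)-2-bromo-5-ethenyl-4-(3-hydroxyprop-1-en-2-yl)-5-methylcyclohex-2-en-1-ol
Product: 10 (1R,4R,5S)-2-bromo-4-{3-[(tert-butyldimethylsilyl)oxy]prop-1-en-2-yl}-5-ethenyl-5-methylcyclohex-2-en-1-ol
Conditions: TBSCl (1.05 equiv), imidazole, CH2Cl2, 0 °C
Reagents that add atoms: tert-butyldimethylsilyl chloride, CC(C)(C)[Si](C)(C)Cl
Why: Silylation is selective for the primary allylic hydroxyl over the secondary C3 hydroxyl, which is flanked by the bromoalkene and must stay free to direct step 10.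

Step 7
Reactants: 11 propiolic acid
Product: 12 2-(trimethylsilyl)ethyl prop-2-ynoate
Conditions: Me3SiCH2CH2OH, DCC, DMAP (5 mol %), CH2Cl2, −20 °C → rt
Reagents that add atoms: 2-(trimethylsilyl)ethanol, C[Si](C)(C)CCO
Why: Steglich esterification of the acid with a primary alcohol at low temperature, with DMAP kept catalytic to avoid conjugate addition to the alkynoate.

Step 8
Reactants: 12 2-(trimethylsilyl)ethyl prop-2-ynoate
Product: 13 2-(trimethylsilyl)ethyl 2-(tributylstannyl)prop-2-enoate
Conditions: n-Bu3SnH (1.05 equiv), Pd(PPh3)4 (2 mol %), THF, 0 °C → rt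
Reagents that add atoms: tributyltin hydride, CCCC[SnH](CCCC)CCCC
Why: Palladium-catalysed cis-hydrostannation of an alkynoate places tin on the carbon α to the ester and hydrogen on the terminal carbon, giving the 1,1-disubstituted vinylstannane.

Step 9
Reactants: 10 (1R,4R,5S)-2-bromo-4-{3-[(tert-butyldimethylsilyl)oxy]prop-1-en-2-yl}-5-ethenyl-5-methylcyclohex-2-en-1-ol; 13 2-(trimethylsilyl)ethyl 2-(tributylstannyl)prop-2-enoate
Product: 14 2-(trimethylsilyl)ethyl 2-[(3R,4S,6R)-3-{3-[(tert-butyldimethylsilyl)oxy]prop-1-en-2-yl}-4-ethenyl-6-hydroxy-4-methylcyclohex-1-en-1-yl]prop-2-enoate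
Conditions: Pd2(dba)3·CHCl3 (5 mol %), AsPh3 (20 mol %), CuI (20 mol %), NMP, 50 °C
Reagents that add atoms: none
Why: Stille coupling, in which zerovalent palladium inserts into the C4–Br bond and CuI assists transmetalation of the hindered α-stannyl acrylate, joins C4 to the acrylate α-carbon under fluoride-free conditions that spare the free hydroxyl, the silyl ether and the silylethyl ester.

Step 10
Reactants: 14 2-(trimethylsilyl)ethyl 2-[(3R,4S,6R)-3-{3-[(tert-butyldimethylsilyl)oxy]prop-1-en-2-yl}-4-ethenyl-6-hydroxy-4-methylcyclohex-1-en-1-yl]prop-2-enoate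
Product: 15 2-(trimethylsilyl)ethyl 2-[(1R,2R,4S,5R,6S)-5-{3-[(tert-butyldimethylsilyl)oxy]prop-1-en-2-yl}-4-ethenyl-2-hydroxy-4-methyl-7-oxabicyclo[4.1.0]heptan-1-yl]prop-2-enoate
Conditions: VO(acac)2 (5 mol %), t-BuOOH (1.5 equiv, decane), CH2Cl2, 0 °C → rt
Reagents that add atoms: tert-butyl hydroperoxide, CC(C)(C)OO
Why: Hydroxyl-directed epoxidation, in which the vanadate ester of the allylic C3 hydroxyl delivers oxygen to C4=C5 on its own (β) face, sets the C5–O stereocentre and the temporary C4 centre, while the electron-poor acrylate alkene and the alkenes without a free allylic hydroxyl are left alone.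

Step 11
Reactants: 16 methyl (2S)-3-hydroxy-2-methylpropanoate
Product: 17 methyl (2S)-3-[(tert-butyldimethylsilyl)oxy]-2-methylpropanoate
Conditions: TBSCl, imidazole, DMF, rt
Reagents that add atoms: tert-butyldimethylsilyl chloride, CC(C)(C)[Si](C)(C)Cl
Why: Standard silylation of the primary hydroxyl, in which the α-stereocentre takes no part.

Step 12
Reactants: 17 methyl (2S)-3-[(tert-butyldimethylsilyl)oxy]-2-methylpropanoate
Product: 18 (2S)-3-[(tert-butyldimethylsilyl)oxy]-2-methylpropanoic acid
Conditions: LiOH·H2O, THF–MeOH–H2O, 0 °C → rt; then 1 M HCl to pH 4, 0 °C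
Reagents that add atoms: lithium hydroxide, [Li+].[OH-]
Why: Saponification with LiOH at low temperature, under which the α-stereocentre of this β-silyloxy ester is expected to survive, followed by mild acidification that keeps the silyl ether.

Step 13
Reactants: 15 2-(trimethylsilyl)ethyl 2-[(1R,2R,4S,5R,6S)-5-{3-[(tert-butyldimethylsilyl)oxy]prop-1-en-2-yl}-4-ethenyl-2-hydroxy-4-methyl-7-oxabicyclo[4.1.0]heptan-1-yl]prop-2-enoate; 18 (2S)-3-[(tert-butyldimethylsilyl)oxy]-2-methylpropanoic acid
Product: 19 2-(trimethylsilyl)ethyl 2-[(1R,2S,4S,5R,6S)-5-{3-[(tert-butyldimethylsilyl)oxy]prop-1-en-2-yl}-2-{[(2S)-3-[(tert-butyldimethylsilyl)oxy]-2-methylpropanoyl]oxy}-4-ethenyl-4-methyl-7-oxabicyclo[4.1.0]heptan-1-yl]prop-2-enoate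
Conditions: PPh3 (2 equiv), DIAD (2 equiv), 18 (2 equiv), toluene, 0 °C → rt
Reagents that add atoms: none
Why: Mitsunobu esterification, in which the carboxylate of 18 displaces the oxyphosphonium group at C3 in an SN2 step from the α face (anti to the oxirane), inverts C3 and installs the side chain at the only free hydroxyl of the molecule.

Step 14
Reactants: 19 2-(trimethylsilyl)ethyl 2-[(1R,2S,4S,5R,6S)-5-{3-[(tert-butyldimethylsilyl)oxy]prop-1-en-2-yl}-2-{[(2S)-3-[(tert-butyldimethylsilyl)oxy]-2-methylpropanoyl]oxy}-4-ethenyl-4-methyl-7-oxabicyclo[4.1.0]heptan-1-yl]prop-2-enoate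
Product: 20 2-(trimethylsilyl)ethyl 2-[(1S,2S,3R,4S,6S)-3-{3-[(tert-butyldimethylsilyl)oxy]prop-1-en-2-yl}-6-{[(2S)-3-[(tert-butyldimethylsilyl)oxy]-2-methylpropanoyl]oxy}-4-ethenyl-2-hydroxy-4-methylcyclohexyl]prop-2-enoate
Conditions: Pd2(dba)3·CHCl3 (2.5 mol %), n-Bu3P (10 mol %), HCO2H (5 equiv), Et3N (2 equiv), 1,4-dioxane, rt
Reagents that add atoms: none
Why: Palladium–formate hydrogenolysis of an alkenyloxirane, in which zerovalent palladium ionises the allylic C4–O bond anti to oxygen and the formate-derived hydride passes from the metal on the α face to the more substituted allyl terminus C4, should leave H α and the acrylate β at C4, cis to the untouched β-hydroxyl at C5.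

Step 15
Reactants: 20 2-(trimethylsilyl)ethyl 2-[(1S,2S,3R,4S,6S)-3-{3-[(tert-butyldimethylsilyl)oxy]prop-1-en-2-yl}-6-{[(2S)-3-[(tert-butyldimethylsilyl)oxy]-2-methylpropanoyl]oxy}-4-ethenyl-2-hydroxy-4-methylcyclohexyl]prop-2-enoate
Product: 21 2-[(1S,2S,3R,4S,6S)-4-ethenyl-2-hydroxy-6-{[(2S)-3-hydroxy-2-methylpropanoyl]oxy}-3-(3-hydroxyprop-1-en-2-yl)-4-methylcyclohexyl]prop-2-enoic acid (CNP0462645.1)
Conditions: TASF, [(Me2N)3S][Me3SiF2] (6 equiv), DMF, 0 °C → rt; then pH 5 NaH2PO4 buffer
Reagents that add atoms: none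
Why: Fluoride-mediated global desilylation removes both silyl ethers and triggers β-elimination of the 2-(trimethylsilyl)ethyl ester to the carboxylate, which cannot lactonise, and the mildly acidic work-up should avoid closure of the C5 hydroxyl onto the acid and leave every stereocentre untouched.

Compound list

1 | coumalic acid (2-oxo-2H-pyran-5-carboxylic acid) | O=C1C=CC(C(=O)O)=CO1 | starting material
2 | 5-bromo-2H-pyran-2-one | O=C1C=CC(Br)=CO1 | intermediate
3 | methacrolein (2-methylprop-2-enal) | C=C(C)C=O | starting material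
4 | (1R,4R,5R)-7-bromo-5-methyl-3-oxo-2-oxabicyclo[2.2.2]oct-7-ene-5-carbaldehyde (formyl α/endo, methyl β on the lactone side) | O=C[C@]1(C)C[C@H]2OC(=O)[C@@H]1C=C2Br | intermediate
5 | (1R,4R,5S)-7-bromo-5-ethenyl-5-methyl-2-oxabicyclo[2.2.2]oct-7-en-3-one | C=C[C@]1(C)C[C@H]2OC(=O)[C@@H]1C=C2Br | intermediate
6 | (1R,4R,5S)-2-bromo-5-ethenyl-4-[2-hydroxy-1,3-bis(trimethylsilyl)propan-2-yl]-5-methylcyclohex-2-en-1-ol (not isolated) | C=C[C@]1(C)C[C@@H](O)C(Br)=C[C@H]1C(O)(C[Si](C)(C)C)C[Si](C)(C)C | intermediate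
7 | (1R,4R,5S)-2-bromo-5-ethenyl-5-methyl-4-[3-(trimethylsilyl)prop-1-en-2-yl]cyclohex-2-en-1-ol (C3–OH β, C6 side chain β) | C=C[C@]1(C)C[C@@H](O)C(Br)=C[C@H]1C(=C)C[Si](C)(C)C | intermediate
8 | (1R,4R,5S)-2-bromo-5-ethenyl-5-methyl-4-{2-[(trimethylsilyl)methyl]oxiran-2-yl}cyclohex-2-en-1-ol (oxirane epimers, not isolated) | C=C[C@]1(C)C[C@@H](O)C(Br)=C[C@H]1C2(C[Si](C)(C)C)CO2 | intermediate
9 | (1R,4R,5S)-2-bromo-5-ethenyl-4-(3-hydroxyprop-1-en-2-yl)-5-methylcyclohex-2-en-1-ol | C=C[C@]1(C)C[C@@H](O)C(Br)=C[C@H]1C(=C)CO | intermediate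
10 | (1R,4R,5S)-2-bromo-4-{3-[(tert-butyldimethylsilyl)oxy]prop-1-en-2-yl}-5-ethenyl-5-methylcyclohex-2-en-1-ol | C=C[C@]1(C)C[C@@H](O)C(Br)=C[C@H]1C(=C)CO[Si](C)(C)C(C)(C)C | intermediate
11 | propiolic acid | C#CC(=O)O | starting material
12 | 2-(trimethylsilyl)ethyl prop-2-ynoate | C#CC(=O)OCC[Si](C)(C)C | intermediate
13 | 2-(trimethylsilyl)ethyl 2-(tributylstannyl)prop-2-enoate | C=C(C(=O)OCC[Si](C)(C)C)[Sn](CCCC)(CCCC)CCCC | intermediate
14 | 2-(trimethylsilyl)ethyl 2-[(3R,4S,6R)-3-{3-[(tert-butyldimethylsilyl)oxy]prop-1-en-2-yl}-4-ethenyl-6-hydroxy-4-methylcyclohex-1-en-1-yl]prop-2-enoate (C3–OH β) | C=C[C@]1(C)C[C@@H](O)C(C(=C)C(=O)OCC[Si](C)(C)C)=C[C@H]1C(=C)CO[Si](C)(C)C(C)(C)C | intermediate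
15 | 2-(trimethylsilyl)ethyl 2-[(1R,2R,4S,5R,6S)-5-{3-[(tert-butyldimethylsilyl)oxy]prop-1-en-2-yl}-4-ethenyl-2-hydroxy-4-methyl-7-oxabicyclo[4.1.0]heptan-1-yl]prop-2-enoate (C4–C5 oxirane β, C3–OH β, acrylate on C4 α) | C=C[C@]1(C)C[C@@H](O)[C@@]2(C(=C)C(=O)OCC[Si](C)(C)C)O[C@H]2[C@H]1C(=C)CO[Si](C)(C)C(C)(C)C | intermediate
16 | methyl (2S)-3-hydroxy-2-methylpropanoate | COC(=O)[C@@H](C)CO | starting material
17 | methyl (2S)-3-[(tert-butyldimethylsilyl)oxy]-2-methylpropanoate | COC(=O)[C@@H](C)CO[Si](C)(C)C(C)(C)C | intermediate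
18 | (2S)-3-[(tert-butyldimethylsilyl)oxy]-2-methylpropanoic acid | OC(=O)[C@@H](C)CO[Si](C)(C)C(C)(C)C | intermediate
19 | 2-(trimethylsilyl)ethyl 2-[(1R,2S,4S,5R,6S)-5-{3-[(tert-butyldimethylsilyl)oxy]prop-1-en-2-yl}-2-{[(2S)-3-[(tert-butyldimethylsilyl)oxy]-2-methylpropanoyl]oxy}-4-ethenyl-4-methyl-7-oxabicyclo[4.1.0]heptan-1-yl]prop-2-enoate (C3 ester α, oxirane β) | C=C[C@]1(C)C[C@H](OC(=O)[C@@H](C)CO[Si](C)(C)C(C)(C)C)[C@@]2(C(=C)C(=O)OCC[Si](C)(C)C)O[C@H]2[C@H]1C(=C)CO[Si](C)(C)C(C)(C)C | intermediate
20 | 2-(trimethylsilyl)ethyl 2-[(1S,2S,3R,4S,6S)-3-{3-[(tert-butyldimethylsilyl)oxy]prop-1-en-2-yl}-6-{[(2S)-3-[(tert-butyldimethylsilyl)oxy]-2-methylpropanoyl]oxy}-4-ethenyl-2-hydroxy-4-methylcyclohexyl]prop-2-enoate (C4 acrylate β, C5–OH β) | C=C[C@]1(C)C[C@H](OC(=O)[C@@H](C)CO[Si](C)(C)C(C)(C)C)[C@@H](C(=C)C(=O)OCC[Si](C)(C)C)[C@@H](O)[C@H]1C(=C)CO[Si](C)(C)C(C)(C)C | intermediate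
21 | 2-[(1S,2S,3R,4S,6S)-4-ethenyl-2-hydroxy-6-{[(2S)-3-hydroxy-2-methylpropanoyl]oxy}-3-(3-hydroxyprop-1-en-2-yl)-4-methylcyclohexyl]prop-2-enoic acid | C=C[C@]1(C)C[C@H](OC(=O)[C@@H](C)CO)[C@@H](C(=C)C(=O)O)[C@@H](O)[C@H]1C(=C)CO | target

Total step count: 15 (steps 1–6, 9, 10 and 13–15 on the main line; steps 7–8 for stannane 13; steps 11–12 for acid 18).
Longest linear sequence: 11 steps, from coumalic acid 1 to target 21.

Steps most likely to fail

Step 2. The pyrone carbonyl may compete with methacrolein for the boron cation and stall turnover, and the bulk of the catalyst-bound formyl group may erode endo and enantioface selectivity. The fallback uses known chemistry and sets out from 2 and 3. The uncatalysed cycloaddition is run thermally (3 in excess, toluene, 90 °C, sealed tube, trace BHT), as established for bromo-2-pyrones with α-substituted acrylic dienophiles. It should give racemic endo 7-bromo-5-methyl-3-oxo-2-oxabicyclo[2.2.2]oct-7-ene-5-carbaldehyde F1. Preparative chromatography on a chiral stationary phase (amylose tris(3,5-dimethylphenylcarbamate), CO2/2-propanol) then separates the antipodes. The (1R,4R,5R) enantiomer is compound 4, where the route is rejoined before step 3.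

Step 14. Three processes threaten it: loss of facial fidelity through η3–η1–η3 exchange at the unsubstituted CH2 terminus of the allyl complex, hydride delivery to that terminus instead of C4, and β-elimination of the neighbouring C3 acyloxy group from the allylpalladium intermediate. The fallback sets out from 15 and exchanges the order of the last two constructive steps. The same formate hydrogenolysis is run on the free epoxy alcohol. There both oxygen substituents at C3 and C5 lie on the β face, no ester flanks the allyl terminus and the α face of C4 is open. This should give the 3β,5β-diol acrylate F2. Mitsunobu esterification with 18 then inverts the less hindered C3 carbinol, C5 being flanked by two branched carbons, and the route is rejoined at 20.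

Step 13. Displacement at a carbinol that sits next to a fully substituted oxirane carbon may be slow with a weakly acidic aliphatic acid, so that elimination or acylation with retention through an acyloxyphosphonium species takes over. The fallback sets out from 15. The hydroxyl is first converted into the C3 β-triflate F3 (Tf2O, pyridine, CH2Cl2, −30 °C). This is displaced with the caesium salt of 18 (from 18 and Cs2CO3; 18-crown-6, toluene, rt). That sulfonate displacement by a free carboxylate does not depend on the acidity of the acid, and it gives 19, where the route is rejoined.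

Further compounds

F1 | step 2 | racemic (1R*,4R*,5R*)-7-bromo-5-methyl-3-oxo-2-oxabicyclo[2.2.2]oct-7-ene-5-carbaldehyde | O=C[C@]1(C)C[C@H]2OC(=O)[C@@H]1C=C2Br.O=C[C@@]1(C)C[C@@H]2OC(=O)[C@H]1C=C2Br
F2 | step 14 | 2-(trimethylsilyl)ethyl 2-[(1R,2S,3R,4S,6R)-3-{3-[(tert-butyldimethylsilyl)oxy]prop-1-en-2-yl}-4-ethenyl-2,6-dihydroxy-4-methylcyclohexyl]prop-2-enoate | C=C[C@]1(C)C[C@@H](O)[C@@H](C(=C)C(=O)OCC[Si](C)(C)C)[C@@H](O)[C@H]1C(=C)CO[Si](C)(C)C(C)(C)C
F3 | step 13 | (1S,2R,4S,5R,6S)-5-{3-[(tert-butyldimethylsilyl)oxy]prop-1-en-2-yl}-4-ethenyl-4-methyl-1-{3-oxo-3-[2-(trimethylsilyl)ethoxy]prop-1-en-2-yl}-7-oxabicyclo[4.1.0]heptan-2-yl trifluoromethanesulfonate | C=C[C@]1(C)C[C@@H](OS(=O)(=O)C(F)(F)F)[C@@]2(C(=C)C(=O)OCC[Si](C)(C)C)O[C@H]2[C@H]1C(=C)CO[Si](C)(C)C(C)(C)C
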